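## The problem

Epimedonin G (17) is an achiral 2-aryloxychromone: ring A is a benzene ring with oxygen on C5, C7 and C8a, a 3-methylbut-2-enyl (prenyl) group on C8 and hydrogen on C6; ring C is the 4-pyranone; C2 of ring C carries, through an ether oxygen, the 4-hydroxyphenyl ring B. There is no stereocentre and no alkene geometry to control, so the whole difficulty is positional and chemoselective. First, C6 and C8 each lie between two oxygens and are almost equal as nucleophiles, and in an open-chain aryl ketone precursor the two oxygens ortho to the acyl carbon are almost equal as ring-closing partners; late prenylation or late ring closure therefore tends to give the 6-prenyl isomer as well. Second, C2 is bonded to O1 and to the aryloxy oxygen: it is a carbonic-acid-level carbon inside a vinylogous carbonate, and nucleophiles or hot aqueous acid or base displace the aryloxy group, so the C2–OAr unit should be made late and in non-nucleophilic media. Third, the prenyl alkene is attacked by the peracids that a 2-sulfonylchromone route needs, is reduced under the hydrogenolysis that benzyl ethers need, and under strong acid is captured by the neighbouring O7 to give a chromane, which excludes methyl ethers. Three phenols must therefore be released at the end under mild conditions. The feature that makes the key step possible: on ring A the ring oxygen O1 (on C8a) and the prenyl-bearing C8 are ortho neighbours, the pattern left by a Claisen rearrangement of an aryl 1,1-dimethylallyl ether, and C2 of ring C, with its two oxygens, is what the oxygen-bearing carbon of an aryl alkynyl ether becomes when a phenol adds to it; O1 can therefore first hand the prenyl group to C8 and then close ring C onto an aryloxy-substituted ynone in one operation.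

## Retrosynthesis

**Disconnection 1 (17 to 16; three protecting-group O–C bonds).** The three phenolic O–H bonds are traced back to O–CH2OCH3 bonds in 16. Methoxymethyl ethers are preferred to benzyl ethers (hydrogenolysis would saturate the prenyl alkene) and to methyl ethers (their cleavage needs Lewis acids that cyclise the prenyl group onto O7). They also tolerate the organolithium, the oxidation and the heating that come before. 16 is no simpler in skeleton, but it removes every acidic hydrogen from the key step. The forward reaction must hydrolyse three aryl acetals with acid dilute enough to leave the prenyl alkene and C2 alone.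

**Disconnection 2 (16 to 13; bonds O1–C2 and C8–C1''; the key step).** Cutting O1–C2 as a retro-oxa-Michael addition opens ring C to the ortho-hydroxyaryl ynone 15, in which C2 and C3 are the two carbons of an alkyne and the ring-B oxygen already sits on C2. Cutting C8–C1'' as a retro-Claisen rearrangement (through dienone 14) moves the five prenyl carbons back onto O1 as a 1,1-dimethylallyl ether, which gives 13. Against the neighbouring cuts: cutting C2–OAr leaves the C6/C8 question open and needs a leaving group at C2 that is made with a peracid; cutting C8–C1'' alone asks an electrophile to choose between C6 and C8; cutting O1–C2 alone asks a ketone to choose between two ortho oxygens. In 13 these choices no longer exist: one oxygen bears the allyl group, that oxygen has one ortho carbon bearing hydrogen, and the other ortho oxygen is blocked. 13 is much simpler than 16: one ring fewer, no C-prenyl group, and it is assembled from two monocyclic pieces. The forward reaction must deliver the allyl unit to C8 and not to the acyl-bearing carbon, close in the 6-endo mode, and run without acid or nucleophile that would ionise the tertiary ether or add to the ynone.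

**Disconnection 3 (13 to 5 and 9; bond C3–C4).** The ynone is cut between the carbonyl carbon C4 and the alkyne carbon C3, with the oxidation level adjusted through the propargylic alcohol 12, which comes from aldehyde 5 and lithium acetylide 11. 11 is the alkynyl ether of ring B; it is made in the flask from the dichlorovinyl ether 9 through chloroalkyne 10, and 9 comes from phenol 6 and trichloroethylene 7 through dichloroacetylene 8. This cut is preferred to forming the C2–O(ring B) bond on a finished chromone because the aryloxy oxygen is attached to the future C2 while that carbon is still an unreactive sp carbon, and no sulfur group or strong oxidant is needed. 5 and 9 are both simple benzene derivatives. The forward steps must add an acetylide to a hindered, electron-rich aldehyde and oxidise an acid-labile carbinol under neutral conditions; the allyl ether on O1 keeps that oxygen out of both.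

**Disconnection 4 (5 to 1; bond O1–C(CH3)2 and two protecting-group bonds).** The tertiary allyl ether 5 is traced back through the propargyl ether 4 (semihydrogenation) to phenol 2 and the tertiary propargylic chloride 3; 2 comes from 2,4,6-trihydroxybenzaldehyde 1. The three oxygens of 1 are told apart by the formyl group: the two that are not held in the hydrogen bond take the acetal groups, and the remaining ortho oxygen, the future O1, takes the C5 unit. This is preferred to a differentiation on a symmetric phloroglucinol ether, which would be statistical. The forward steps must alkylate a hydrogen-bonded, crowded phenol with a tertiary electrophile (hence copper catalysis) and reduce an alkyne to an alkene without touching the aldehyde.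

## Roads not taken

**Alternative 1:** cut at C2–O(ring B), the most obvious disconnection. Forward key step: addition–elimination of phenol 6 at C2 of the 2-(methylsulfonyl)chromone A1 to give the prenyl-free aryloxychromone A2, followed by prenylation at C8 and deprotection. A1 is reached only through S-oxidation with a peracid, so the prenyl alkene cannot be present before that point. The prenyl group must then be introduced last on A2, where C6 and C8 are both flanked by two oxygens. Direct C-alkylation there is unselective, and a relay of the prenyl group from O5 to C8 by two consecutive [3,3] shifts needs selective liberation of O5 and heating of the finished vinylogous carbonate. The chosen plan removes the C6/C8 choice by connectivity, needs no sulfur and no peracid, and is shorter.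

**Alternative 2:** cut at C4a–C4 and C8a–O1 together, an aryne route. Forward key step: fluoride-induced formation (CsF) of aryne A5 from the ortho-silylaryl triflate A3, attack of the carboxylate of the aryloxypropiolic acid A4 on C8a, acyl transfer to the aryl anion at C4a (net insertion of the aryne into the C–O bond of the acid), and closure of the resulting phenoxide onto the ynone to give 16. The side of attack would be right: the C5–O bond next to C4a polarises the triple bond so that the nucleophile adds to the remote carbon C8a and the anion develops at C4a. The plan is nevertheless poorer. A3 already contains the prenyl/oxygen pattern and needs three further operations on top of it (directed ortho-silylation, unmasking, triflation), so the run-up is longer than the whole chosen route to 13. The nucleophile must enter at the aryne carbon crowded by the prenyl group, where sterics oppose the electronic bias. A4 is a push–pull alkynoic acid that is expected to decarboxylate or add to itself under hot fluoride conditions. The chosen route reaches the same intermediate 15 without these liabilities.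

**Alternative 3:** cut at C2–O(ring B) in the sense of an oxygen insertion. Forward key step: the 2-hydroxyflavanone A6 (the cyclic hemiketal of a 1,3-diketone of the flavonoid series) is converted into the 2-hydroperoxide A7, and a Hock/Criegee 1,2-shift of the electron-rich ring B from C2 to oxygen gives a dioxocarbenium ion that loses H3 to give 16. The idea borrows all of flavone chemistry, but it does not touch the C6/C8 problem, since A6 must still be made with the prenyl group in place. The acid needed to form A7 also dehydrates A6 irreversibly across C2–C3, peroxide and acid together endanger the prenyl alkene and the electron-rich ring A, and the dioxocarbenium ion can also collapse with loss of the aryloxy group. The chosen plan makes C2 with both oxygens from an alkyne carbon and needs neither peroxide nor acid.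

Key step: step 7

Remark: compounds 12 and 14 are racemic; both stereocentres disappear within the route and the target has none, so no enantiocontrol is needed.

## Route

Step 1
Reactants: 1 2,4,6-trihydroxybenzaldehyde
Product: 2 2-hydroxy-4,6-bis(methoxymethoxy)benzaldehyde
Conditions: MOMCl (2.2 equiv), i-Pr2NEt, CH2Cl2, 0 °C to rt
Reagents that add atoms: chloromethyl methyl ether (MOMCl), COCCl
Why: O-alkylation of the two phenols that are not tied up; once one ortho oxygen is protected the other is held by the hydrogen bond to the formyl oxygen and stays free, which is the well-known selective bis-protection of this aldehyde. This single event marks the oxygen that will become O1.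

Step 2
Reactants: 2 2-hydroxy-4,6-bis(methoxymethoxy)benzaldehyde; 3 3-chloro-3-methylbut-1-yne
Product: 4 4,6-bis(methoxymethoxy)-2-[(2-methylbut-3-yn-2-yl)oxy]benzaldehyde
Conditions: CuCl2·2H2O (1 mol %), DBU, MeCN, 0 °C to rt
Reagents that add atoms: none
Why: Copper-catalysed propargylic etherification: a copper acetylide of 3 ionises the tertiary chloride and the phenoxide attacks the tertiary carbon. DBU fully deprotonates the salicylaldehyde-type OH, so the hydrogen bond no longer shields it, and electron-poor phenoxides are established partners in this reaction.

Step 3
Reactants: 4 4,6-bis(methoxymethoxy)-2-[(2-methylbut-3-yn-2-yl)oxy]benzaldehyde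
Product: 5 4,6-bis(methoxymethoxy)-2-[(2-methylbut-3-en-2-yl)oxy]benzaldehyde
Conditions: H2 (1 atm), Pd/CaCO3 poisoned with Pb(OAc)2, quinoline, EtOAc, rt
Reagents that add atoms: none
Why: Semihydrogenation of a terminal alkyne to the vinyl group on lead-poisoned palladium; the aldehyde, the acetals and the arene are inert under these conditions and uptake is stopped after one equivalent of hydrogen.

Step 4
Reactants: 6 4-(methoxymethoxy)phenol; 7 trichloroethylene
Product: 9 1-{[(E)-1,2-dichloroethenyl]oxy}-4-(methoxymethoxy)benzene, via dichloroacetylene 8 (not isolated)
Conditions: K2CO3, DMF, 70 °C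
Reagents that add atoms: none
Why: Base converts 7 into dichloroacetylene 8, to which the phenoxide of 6 adds in anti fashion; this is the standard preparation of aryl (E)-1,2-dichlorovinyl ethers. The anti addition fixes the E geometry, which is of no consequence because the alkene becomes an alkyne in step 5.

Step 5
Reactants: 9 1-{[(E)-1,2-dichloroethenyl]oxy}-4-(methoxymethoxy)benzene; 5 4,6-bis(methoxymethoxy)-2-[(2-methylbut-3-en-2-yl)oxy]benzaldehyde
Product: 12 1-{4,6-bis(methoxymethoxy)-2-[(2-methylbut-3-en-2-yl)oxy]phenyl}-3-[4-(methoxymethoxy)phenoxy]prop-2-yn-1-ol (racemic), via aryl chloroethynyl ether 10 (not isolated), via lithium aryloxyacetylide 11 (not isolated)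
Conditions: 9 (1.3 equiv), n-BuLi (2.0 equiv per 9), THF, −78 to −40 °C; then 5, −78 °C; then H2O
Reagents that add atoms: none
Why: Deprotonation and β-elimination of 9 give chloroalkyne 10, chlorine–lithium exchange gives acetylide 11 (the standard entry to aryl alkynyl ethers), and 1,2-addition to the non-enolisable aldehyde 5 gives racemic 12. O1 is masked as the tertiary allyl ether, so no phenoxide consumes base or attacks the alkynyl ether. 12 is prone to an acid-triggered Meyer–Schuster shift and is taken on crude.

Step 6
Reactants: 12 1-{4,6-bis(methoxymethoxy)-2-[(2-methylbut-3-en-2-yl)oxy]phenyl}-3-[4-(methoxymethoxy)phenoxy]prop-2-yn-1-ol (racemic)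
Product: 13 1-{4,6-bis(methoxymethoxy)-2-[(2-methylbut-3-en-2-yl)oxy]phenyl}-3-[4-(methoxymethoxy)phenoxy]prop-2-yn-1-one
Conditions: MnO2 (activated, excess), CH2Cl2, rt
Reagents that add atoms: none
Why: MnO2 oxidation of a benzylic and propargylic alcohol under neutral, non-aqueous conditions; the carbinol stereocentre is removed, and the alkynyl ether, the vinyl group and the acetals do not react with this oxidant.

Step 7
Reactants: 13 1-{4,6-bis(methoxymethoxy)-2-[(2-methylbut-3-en-2-yl)oxy]phenyl}-3-[4-(methoxymethoxy)phenoxy]prop-2-yn-1-one
Product: 16 5,7-bis(methoxymethoxy)-2-[4-(methoxymethoxy)phenoxy]-8-(3-methylbut-2-en-1-yl)-4H-chromen-4-one, via Claisen dienone 14 (not isolated), via ortho-hydroxyaryl ynone 15 (not isolated)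
Conditions: PhMe, 110 °C (sealed tube, base-washed glass); then K2CO3 (cat.), acetone, rt
Reagents that add atoms: none
Why: Heating starts an aromatic Claisen rearrangement of the aryl 1,1-dimethylallyl ether: the O1–C(CH3)2 bond breaks while the vinyl CH2 bonds to the only hydrogen-bearing ortho carbon (the future C8), giving dienone 14, which tautomerises to the ortho-prenyl phenol 15. The liberated O1–H, held next to the ketone by a hydrogen bond, then adds to the β-carbon of the aryloxy-ynone (oxa-Michael addition) and protonation at C3 gives the 4-pyranone ring C; catalytic K2CO3 at room temperature completes any unfinished closure. The closest known reaction types are the Claisen rearrangement of aryl 1,1-dimethylallyl ethers to ortho-prenylphenols, the cyclisation of ortho-hydroxyaryl ynones to chromones, and the addition of O–H nucleophiles to the β-carbon of alkoxyethynyl ketones. Ring C is closed in the 6-endo-dig mode; the 5-exo-dig mode (attack at the α-carbon) is disfavoured because only β-attack gives a ketone-stabilised allenolate. No stereocentre results: the sp3 carbon of 14 is lost on tautomerisation. Three selectivities are needed and each is built into 13: the shift goes to C8 and not to the acyl-bearing ipso carbon because only C8 carries hydrogen and allows irreversible tautomerisation; ring closure can use only O1 because the other ortho oxygen (O5) is a methoxymethyl ether, so the 6-prenyl isomer cannot form; the aryloxy group stays on C2 because addition to an alkyne has no leaving-group step. Neutral, aprotic conditions keep the tertiary allyl ether from ionising before it rearranges.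

Step 8
Reactants: 16 5,7-bis(methoxymethoxy)-2-[4-(methoxymethoxy)phenoxy]-8-(3-methylbut-2-en-1-yl)-4H-chromen-4-one
Product: 17 Epimedonin G, 5,7-dihydroxy-2-(4-hydroxyphenoxy)-8-(3-methylbut-2-en-1-yl)-4H-chromen-4-one
Conditions: HCl (3 M aq.), i-PrOH–THF, 45 °C
Reagents that add atoms: none
Why: Acid-catalysed hydrolysis of three aryl methoxymethyl acetals, the usual final step for prenylated polyphenols; the acetal on O5 (peri to the C4 carbonyl) should go first. Isopropanol is used in place of methanol to keep nucleophilic exchange at C2 low, and the temperature is kept mild for the prenyl alkene.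

## Compound list

1 | 2,4,6-trihydroxybenzaldehyde | O=Cc1c(O)cc(O)cc1O | starting material
2 | 2-hydroxy-4,6-bis(methoxymethoxy)benzaldehyde | O=Cc1c(O)cc(OCOC)cc1OCOC | intermediate
3 | 3-chloro-3-methylbut-1-yne | C#CC(C)(C)Cl | starting material
4 | 4,6-bis(methoxymethoxy)-2-[(2-methylbut-3-yn-2-yl)oxy]benzaldehyde | O=Cc1c(OC(C)(C)C#C)cc(OCOC)cc1OCOC | intermediate
5 | 4,6-bis(methoxymethoxy)-2-[(2-methylbut-3-en-2-yl)oxy]benzaldehyde | O=Cc1c(OC(C)(C)C=C)cc(OCOC)cc1OCOC | intermediate
6 | 4-(methoxymethoxy)phenol | COCOc1ccc(O)cc1 | starting material
7 | trichloroethylene | ClC=C(Cl)Cl | starting material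
8 | dichloroacetylene | ClC#CCl | intermediate
9 | 1-{[(E)-1,2-dichloroethenyl]oxy}-4-(methoxymethoxy)benzene | Cl/C=C(/Cl)Oc1ccc(OCOC)cc1 | intermediate
10 | 1-[(chloroethynyl)oxy]-4-(methoxymethoxy)benzene | ClC#COc1ccc(OCOC)cc1 | intermediate
11 | lithium [4-(methoxymethoxy)phenoxy]ethynide | [Li]C#COc1ccc(OCOC)cc1 | intermediate
12 | 1-{4,6-bis(methoxymethoxy)-2-[(2-methylbut-3-en-2-yl)oxy]phenyl}-3-[4-(methoxymethoxy)phenoxy]prop-2-yn-1-ol (racemic) | OC(C#COc1ccc(OCOC)cc1)c1c(OC(C)(C)C=C)cc(OCOC)cc1OCOC | intermediate
13 | 1-{4,6-bis(methoxymethoxy)-2-[(2-methylbut-3-en-2-yl)oxy]phenyl}-3-[4-(methoxymethoxy)phenoxy]prop-2-yn-1-one | O=C(C#COc1ccc(OCOC)cc1)c1c(OC(C)(C)C=C)cc(OCOC)cc1OCOC | intermediate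
14 | 3,5-bis(methoxymethoxy)-2-{3-[4-(methoxymethoxy)phenoxy]prop-2-ynoyl}-6-(3-methylbut-2-en-1-yl)cyclohexa-2,4-dien-1-one (racemic) | O=C(C#COc1ccc(OCOC)cc1)C1=C(OCOC)C=C(OCOC)C(CC=C(C)C)C1=O | intermediate
15 | 1-[2-hydroxy-4,6-bis(methoxymethoxy)-3-(3-methylbut-2-en-1-yl)phenyl]-3-[4-(methoxymethoxy)phenoxy]prop-2-yn-1-one | O=C(C#COc1ccc(OCOC)cc1)c1c(O)c(CC=C(C)C)c(OCOC)cc1OCOC | intermediate
16 | 5,7-bis(methoxymethoxy)-2-[4-(methoxymethoxy)phenoxy]-8-(3-methylbut-2-en-1-yl)-4H-chromen-4-one | CC(C)=CCc1c(OCOC)cc(OCOC)c2c(=O)cc(Oc3ccc(OCOC)cc3)oc12 | intermediate
17 | Epimedonin G, 5,7-dihydroxy-2-(4-hydroxyphenoxy)-8-(3-methylbut-2-en-1-yl)-4H-chromen-4-one | CC(C)=CCc1c(O)cc(O)c2c(=O)cc(Oc3ccc(O)cc3)oc12 | target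

## Step count and least certain steps

Total: 8 steps. Longest linear sequence: 7 steps (1, 2, 3, 5, 6, 7, 8); step 4 is a one-step branch.

**Step 7 (key step).** Most likely to go wrong: thermal degradation or oligomerisation of the push–pull ynone during the time the sigmatropic shift needs; ionisation of the tertiary allyl ether by adventitious acid, with loss of the C5 unit before it has migrated; some migration to the para position through ipso attack and a following Cope shift. Fallback, setting out from 5 and returning at 16: 5 is heated alone, so that the same Claisen rearrangement runs on a robust aldehyde and should give 2-hydroxy-4,6-bis(methoxymethoxy)-3-(3-methylbut-2-en-1-yl)benzaldehyde F1. The hindered phenol is silylated (TBSOTf, 2,6-lutidine) to the tert-butyldimethylsilyl ether F2. Addition of 11 gives the racemic propargylic alcohol F3, and MnO2 gives the silyl-protected ynone F4. Buffered fluoride (TBAF, AcOH, THF, 0 °C) then releases the phenoxide of 15, which should close to 16 at low temperature. The pericyclic step and the ring closure are thus separated, at the price of three more steps.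

**Step 2.** Most likely to go wrong: slow O-alkylation, because the phenoxide is deactivated by the ortho-formyl group and crowded, while the tertiary chloride is consumed by elimination or by copper-mediated alkyne coupling. Fallback, setting out from 2 and returning at 5: Tsuji–Trost O-allylation with tert-butyl 2-methylbut-3-en-2-yl carbonate F5 (one step from the commercial tertiary allylic alcohol) and Pd(PPh3)4, a zerovalent palladium catalyst, in THF at 0 °C. Ionisation gives a 1,1-dimethylallyl–palladium cation and tert-butoxide, which deprotonates 2. Attack of the phenoxide at the more substituted allyl terminus is the kinetic outcome with this carbonate and should give 5 directly, so that 4 and step 3 are bypassed.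

**Step 5.** Most likely to go wrong: acid-triggered ionisation of the doubly activated carbinol during work-up or chromatography (Meyer–Schuster rearrangement to an aryl cinnamate); and, if the chlorine–lithium exchange is incomplete, addition of butyllithium to the aldehyde. Fallback, setting out from 5 and returning at 13: Pinnick oxidation (NaClO2, NaH2PO4, 2-methylbut-2-ene) of 5 to 4,6-bis(methoxymethoxy)-2-[(2-methylbut-3-en-2-yl)oxy]benzoic acid F6, then conversion (carbonyldiimidazole, then N,O-dimethylhydroxylamine) into the N-methoxy-N-methylamide F7. Acylation of 11 with F7 should give ynone 13 directly through a stable tetrahedral chelate; the acid-labile carbinol 12 and step 6 are avoided.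

**Step 8.** Most likely to go wrong: once O7 is free, acid-induced attack of O7 on the protonated prenyl alkene (chromane formation); and solvolysis at C2 of the protonated chromone with loss of the aryloxy group. Fallback, setting out from 16 and returning at 17: silyl transfer under non-protic conditions (TMSOTf, 2,2'-bipyridyl, MeCN, 0 °C), in which each aryl acetal is activated as a pyridinium salt and the aryl oxygen is silylated, should give the tris(trimethylsilyl) ether F8. Neutral aqueous hydrolysis of F8 then gives 17 without the prenyl alkene or C2 meeting a strong protic acid.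

## Further compounds

F1 | step 7 | 2-hydroxy-4,6-bis(methoxymethoxy)-3-(3-methylbut-2-en-1-yl)benzaldehyde | O=Cc1c(O)c(CC=C(C)C)c(OCOC)cc1OCOC
F2 | step 7 | 2-[(tert-butyldimethylsilyl)oxy]-4,6-bis(methoxymethoxy)-3-(3-methylbut-2-en-1-yl)benzaldehyde | O=Cc1c(O[Si](C)(C)C(C)(C)C)c(CC=C(C)C)c(OCOC)cc1OCOC
F3 | step 7 | 1-{2-[(tert-butyldimethylsilyl)oxy]-4,6-bis(methoxymethoxy)-3-(3-methylbut-2-en-1-yl)phenyl}-3-[4-(methoxymethoxy)phenoxy]prop-2-yn-1-ol (racemic) | OC(C#COc1ccc(OCOC)cc1)c1c(O[Si](C)(C)C(C)(C)C)c(CC=C(C)C)c(OCOC)cc1OCOC
F4 | step 7 | 1-{2-[(tert-butyldimethylsilyl)oxy]-4,6-bis(methoxymethoxy)-3-(3-methylbut-2-en-1-yl)phenyl}-3-[4-(methoxymethoxy)phenoxy]prop-2-yn-1-one | O=C(C#COc1ccc(OCOC)cc1)c1c(O[Si](C)(C)C(C)(C)C)c(CC=C(C)C)c(OCOC)cc1OCOC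
F5 | step 2 | tert-butyl 2-methylbut-3-en-2-yl carbonate | CC(C)(C)OC(=O)OC(C)(C)C=C
F6 | step 5 | 4,6-bis(methoxymethoxy)-2-[(2-methylbut-3-en-2-yl)oxy]benzoic acid | OC(=O)c1c(OC(C)(C)C=C)cc(OCOC)cc1OCOC
F7 | step 5 | N-methoxy-N-methyl-4,6-bis(methoxymethoxy)-2-[(2-methylbut-3-en-2-yl)oxy]benzamide | CON(C)C(=O)c1c(OC(C)(C)C=C)cc(OCOC)cc1OCOC
F8 | step 8 | 8-(3-methylbut-2-en-1-yl)-5,7-bis[(trimethylsilyl)oxy]-2-{4-[(trimethylsilyl)oxy]phenoxy}-4H-chromen-4-one | CC(C)=CCc1c(O[Si](C)(C)C)cc(O[Si](C)(C)C)c2c(=O)cc(Oc3ccc(O[Si](C)(C)C)cc3)oc12
A1 | alternative 1 | 5,7-bis(methoxymethoxy)-2-(methylsulfonyl)-4H-chromen-4-one | COCOc1cc(OCOC)c2c(=O)cc(S(C)(=O)=O)oc2c1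
A2 | alternative 1 | 5,7-bis(methoxymethoxy)-2-[4-(methoxymethoxy)phenoxy]-4H-chromen-4-one | COCOc1ccc(Oc2cc(=O)c3c(OCOC)cc(OCOC)cc3o2)cc1
A3 | alternative 2 | 3,5-bis(methoxymethoxy)-2-(3-methylbut-2-en-1-yl)-6-(trimethylsilyl)phenyl trifluoromethanesulfonate | CC(C)=CCc1c(OCOC)cc(OCOC)c([Si](C)(C)C)c1OS(=O)(=O)C(F)(F)F
A4 | alternative 2 | 3-[4-(methoxymethoxy)phenoxy]prop-2-ynoic acid | COCOc1ccc(OC#CC(O)=O)cc1
A5 | alternative 2 | 3,5-bis(methoxymethoxy)-6-(3-methylbut-2-en-1-yl)benzyne (1,2-didehydrobenzene) | CC(C)=CCC1=C(OCOC)C=C(OCOC)C#C1
A6 | alternative 3 | 2-hydroxy-5,7-bis(methoxymethoxy)-2-[4-(methoxymethoxy)phenyl]-8-(3-methylbut-2-en-1-yl)chroman-4-one (racemic) | COCOc1ccc(C2(O)CC(=O)c3c(OCOC)cc(OCOC)c(CC=C(C)C)c3O2)cc1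
A7 | alternative 3 | 2-hydroperoxy-5,7-bis(methoxymethoxy)-2-[4-(methoxymethoxy)phenyl]-8-(3-methylbut-2-en-1-yl)chroman-4-one (racemic) | COCOc1ccc(C2(OO)CC(=O)c3c(OCOC)cc(OCOC)c(CC=C(C)C)c3O2)cc1
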